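Ring B holds the one disconnection that matters. C10 carries C1 and C7 carries C11, 1,4 to each other and on the same face once C7 is inverted, so a C1=C11 bridge turns ring B into a bicyclo[2.2.2]octene. Ring-rearrangement metathesis of that cage (14), whose endo C5 chain ends in a vinyl carbinol, cuts the bridge. In one operation it makes C1=C2 (ring A), C11=C12 (isopropenyl) and the cis-decalin 15. The cage comes from creosol by masked o-benzoquinone Diels–Alder chemistry. C15 travels as a methylene group, so C7, C4 and C3 are set afterwards, in that order, under thermodynamic control.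

Key step: step 9

Numbering: the eremophilane numbering of the target is used for every intermediate. Ring A = C1–C5 and C10, ring B = C5–C10, C11–C13 = isopropenyl, C14 on C5, C15 on C4; β is the face of C14.

Design remarks:
- (a) The C8 ketal is removed on the cage, before the key step, where acid can do no harm.
- (b) C15 is carried as =CH2. A C4 stereocentre and C7 would otherwise bias each other's equilibrium, since a 4α-methyl group favours 7α.
- (c) C8 rests as an alcohol from step 10 to step 15. An 8-oxo-7-isopropenyl unit drifts to the conjugated isopropylidene ketone under the base needed at C4, and it loses O9 under electron transfer.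

Assumption: the configuration of camphanate 7 is confirmed by X-ray analysis before it is carried on. Compounds 4 and 5 are racemic and are drawn as the enantiomer that is kept.

Step 1
Reactants: 1 creosol (2-methoxy-4-methylphenol); 2 3-methylbut-3-en-2-one
Product: 4 rac-endo-7-acetyl-3,3-dimethoxy-5,7-dimethylbicyclo[2.2.2]oct-5-en-2-one, via masked o-benzoquinone 3 (not isolated)
Conditions: PhI(OAc)2 (slow addition), MeOH, 2 (10 equiv), 0 °C to rt
Reagents that add atoms: methanol, CO; 3-methylbut-3-en-2-one (2), CC(=C)C(C)=O
Why: Oxidative dearomatisation gives the 6,6-dimethoxy-2,4-dienone, whose Diels–Alder reaction with the α-substituted enone follows the ortho rule (C5 bonds to C10, next to the ketone) and the endo rule (acetyl syn to the new C1=C11 bridge), which fixes C5, C7 and C10 relative to one another.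

Step 2
Reactants: 4 rac-adduct
Product: 5 rac-alcohol (C9-OH anti to the C1=C11 bridge, i.e. 9β; acetyl untouched)
Conditions: NaBH4, MeOH–CH2Cl2, −40 °C
Reagents that add atoms: none
Why: Hydride reduction in which the strained, ketal-activated ring ketone C9 reacts far faster than the neopentyl methyl ketone, and hydride enters from the face of the C1=C11 bridge because C14 blocks the other face, so O9 ends anti to the bridge.

Step 3
Reactants: 5 rac-alcohol; 6 (1S)-(−)-camphanic chloride
Product: 7 (1S)-camphanate of the enantiomer of 5 drawn in the list (single diastereomer after separation)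
Conditions: 6, pyridine, DMAP, CH2Cl2, rt; chromatography and crystallisation
Reagents that add atoms: (1S)-camphanic chloride (6), O=C(Cl)[C@@]12CC[C@@](C)(C(=O)O1)C2(C)C
Why: Classical resolution through diastereomeric esters, which are separable by chromatography or crystallisation, and the crystalline camphanate also allows the absolute configuration to be checked.

Step 4
Reactants: 7 camphanate
Product: 8 enantiopure alcohol (same constitution and relative configuration as 5)
Conditions: K2CO3, MeOH, 40 °C
Reagents that add atoms: none
Why: Base-catalysed transesterification frees the alcohol while ketal, methyl ketone and alkene are inert and no stereocentre can enolise (C10 is a bridgehead, C5 is quaternary).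

Step 5
Reactants: 8 alcohol
Product: 9 tert-butyldimethylsilyl ether of 8 (9β-OTBS)
Conditions: TBSOTf, 2,6-lutidine, CH2Cl2, −78 to 0 °C
Reagents that add atoms: TBSOTf, CC(C)(C)[Si](C)(C)OS(=O)(=O)C(F)(F)F
Why: Silylation with the silyl triflate is chosen because O9 lies 1,3 to C14 and is crowded, and 2,6-lutidine at low temperature does not enolise the methyl ketone or ionise the ketal.

Step 6
Reactants: 9 silyl ether
Product: 11 enol triflate of 9 (C4 bears OTf; C4=C15 is a terminal methylene), via potassium enolate 10 (not isolated)
Conditions: KN(SiMe3)2, THF, −78 °C; then PhNTf2, −78 to 0 °C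
Reagents that add atoms: N-phenylbis(trifluoromethanesulfonimide), O=S(=O)(N(c1ccccc1)S(=O)(=O)C(F)(F)F)C(F)(F)F
Why: Enol triflate formation, in which enolisation can only go toward the methyl group C15 because C5 is quaternary, so O-sulfonylation gives a single 1,1-disubstituted vinyl triflate.

Step 7
Reactants: 11 enol triflate
Product: 12 keto triflate (C8 ketone, 9β-OTBS, vinyl triflate on C5)
Conditions: TsOH·H2O (20 mol %), acetone–H2O (10:1), 40 °C
Reagents that add atoms: water, O
Why: Acid-catalysed ketal hydrolysis is done on the robust cage, where C7 is a bridgehead that cannot enolise and the vinyl triflate and hindered silyl ether tolerate the medium, so no acid ever meets the later bis-allylic alcohol or the β,γ-unsaturated ketone.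

Step 8
Reactants: 12 keto triflate; 13 acrolein
Product: 14 cage vinyl carbinol: endo bicyclo[2.2.2]octenone with C8=O, 9β-OTBS and a 3-hydroxypenta-1,4-dien-2-yl chain (C4(=C15H2)–C3H(OH)–C2H=CH2) on C5, both C3 epimers
Conditions: 13 (5 equiv), CrCl2 (6 equiv), NiCl2 (2 mol %), DMF, rt
Reagents that add atoms: acrolein (13), C=CC=O
Why: Nozaki–Hiyama–Kishi coupling, in which zerovalent nickel inserts into the C4–OTf bond and transmetalation to trivalent chromium gives a nucleophile that adds 1,2 to the aldehyde only, so the C8 ketone and the silyl ether survive, and the C3 epimer mixture is harmless because C3 is oxidised in step 11.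

Step 9
Reactants: 14 cage vinyl carbinol
Product: 15 7-epi cis-decalin: 9β-silyloxy-3-hydroxyeremophila-1,4(15),11-trien-8-one with 7α-isopropenyl, 5β-methyl and 10β-H, both C3 epimers
Conditions: second-generation Hoveyda–Grubbs catalyst (H2IMes)Cl2Ru=CH(C6H4-2-O-i-Pr) (10 mol %, in portions), ethylene (1 atm), 1,4-benzoquinone (20 mol %), toluene (5 mM), 80 °C
Reagents that add atoms: ethylene, C=C
Why: Ring-rearrangement metathesis: the Ru methylidene kept alive by ethylene adds across the strained C1=C11 bridge with Ru on the less substituted C1, the reverse of a ring closure to a trisubstituted olefin, which releases C11=C12 and leaves a C1 alkylidene that closes on the vinyl group to C1=C2 and regenerates the methylidene. Initiation at the vinyl carbinol followed by intramolecular attack on the bridge passes through a disubstituted C11 alkylidene of the kind met in closures to tetrasubstituted olefins, and full ethenolysis followed by ring closure is a third channel, but all three end in 15. The closest known reactions are the ring-rearrangement metatheses of bicyclo[2.2.2]octenes from masked o-benzoquinone adducts to cis-fused bicycles, the methyl group on the bridge being the demanding feature here. Ring A closes as a cyclohexene by six-membered ring-closing metathesis, which is possible only because the endo adduct holds the C5 chain syn to the bridge. No stereocentre is created: C5, C9 and C10 are carried over, the cis fusion follows from the cage, and C7 necessarily keeps its isopropenyl group cis to C1 (7α). As for selectivity, only closure of C2 onto C1 gives an unstrained ring, the hindered C4=C15 methylene and the new isopropenyl group are 1,1-disubstituted spectators whose exchange with ethylene is degenerate, relief of cage strain drives the process, and benzoquinone suppresses Ru–H migration of the allylic alcohol and of the β,γ-enone.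

Step 10
Reactants: 15 7-epi decalin ketone
Product: 17 7β-configured 3,8-diol (9β-OTBS; 8α-OH; both C3 epimers), via 7β-ketone 16 (not isolated)
Conditions: DBU (0.2 equiv), CH2Cl2, 0 °C to rt; then MeOH, NaBH4, −20 °C
Reagents that add atoms: none
Why: Base-mediated epimerisation through the extended enolate followed by hydride reduction: with C4 still sp2 the only low-energy form is the chair–chair conformer with 7β-isopropenyl and 9β-OTBS equatorial (7α either clashes 1,3-diaxially with C4 or forces the OTBS group axial against C14), brief amine catalysis reprotonates C7 faster than C12, and immediate reduction (axial attack, equatorial 8α-OH, configuration without consequence) removes the ketone before the harsher steps ahead.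

Step 11
Reactants: 17 diol
Product: 18 cross-conjugated dienone (eremophila-1,4(15),11-trien-3-one with 8α-OH and 9β-OTBS)
Conditions: MnO2 (activated, 20 equiv), CH2Cl2, rt
Reagents that add atoms: none
Why: Allylic oxidation with MnO2 takes only the doubly allylic C3 carbinol, merges both C3 epimers into one compound and leaves the saturated, crowded 8-OH alone.

Step 12
Reactants: 18 dienone
Product: 20 4β-methyl 3-ketone (8α-OH; 9β-OTBS; 7β-isopropenyl), via C4-epimeric ketone 19 (not isolated)
Conditions: [(Ph3P)CuH]6 (0.5 equiv), H2O (10 equiv), degassed toluene, rt; then DBU (2 equiv), 60 °C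
Reagents that add atoms: none
Why: Copper hydride conjugate reduction saturates both enone C=C bonds and spares the isolated isopropenyl group, and enolate protonation followed by DBU equilibration puts C15 equatorial (4β) because the diequatorial 7β,9β ring B locks the conformer in which a 4α-methyl group would be 1,3-diaxial to C9.

Step 13
Reactants: 20 ketone
Product: 21 3α,8α-diol (3α-OH equatorial, trans to the 4β-methyl group)
Conditions: Li, NH3(l)–THF, EtOH, −78 °C; NH4Cl
Reagents that add atoms: none
Why: Dissolving-metal ketone reduction gives the more stable equatorial alcohol, the outcome known for ketones flanked by a syn-axial methyl group such as 11-oxo steroids, whereas hydrides would be steered by axial C14 to the axial 3β-alcohol, and nothing else is reducible because C8 is an alcohol and the alkene is isolated.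

Step 14
Reactants: 21 diol; 22 tiglic acid
Product: 23 3α-tiglate (8α-OH free, 9β-OTBS)
Conditions: 22 (1.3 equiv), DCC, DMAP, CH2Cl2, 0 °C to rt
Reagents that add atoms: tiglic acid (22), C/C=C(\C)C(=O)O
Why: Steglich esterification acylates the accessible equatorial 3α-OH while the 8-OH, wedged between the isopropenyl and silyloxy groups, stays free, and tiglic acid is the stable E isomer and keeps its geometry.

Step 15
Reactants: 23 hydroxy tiglate
Product: 24 8-ketone (3α-tiglate, 9β-OTBS, 7β-isopropenyl)
Conditions: Dess–Martin periodinane, CH2Cl2, rt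
Reagents that add atoms: none
Why: Dess–Martin oxidation restores C8=O under non-basic conditions, so the isopropenyl double bond stays out of conjugation and C7 and C9 keep their already stable equatorial configurations.

Step 16
Reactants: 24 silyloxy ketone
Product: 25 9β-hydroxy-8-ketone (α-ketol, 3α-tiglate)
Conditions: HF·pyridine, THF, 0 °C to rt
Reagents that add atoms: none
Why: Fluoride-mediated desilylation in a mildly acidic medium avoids the enolate chemistry (ketol shift, double-bond drift) that basic fluoride could start, and ester and alkenes are inert.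

Step 17
Reactants: 25 α-ketol; 26 senecioic acid (3-methylbut-2-enoic acid)
Product: 27 target, 3α-tigloyloxy-9β-senecioyloxyeremophil-11-en-8-one (3R,4R,5R,7R,9R,10S)
Conditions: 26 (1.5 equiv), DCC, DMAP, CH2Cl2, 0 °C to rt
Reagents that add atoms: senecioic acid (26), CC(C)=CC(=O)O
Why: Steglich esterification of the unhindered equatorial 9β-OH is mild enough to keep the senecioate conjugated and to leave C7 and C9, both in their thermodynamically preferred equatorial arrangement, unchanged.

Compound list
1 | creosol (2-methoxy-4-methylphenol) | COc1cc(C)ccc1O | starting material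
2 | 3-methylbut-3-en-2-one | CC(=C)C(C)=O | starting material
3 | 6,6-dimethoxy-4-methylcyclohexa-2,4-dien-1-one (masked o-benzoquinone) | COC1(OC)C=C(C)C=CC1=O | intermediate
4 | rac-endo-7-acetyl-3,3-dimethoxy-5,7-dimethylbicyclo[2.2.2]oct-5-en-2-one (acetyl syn to the alkene bridge; racemate, kept enantiomer drawn) | CC(=O)[C@@]1(C)C[C@H]2C(C)=C[C@@H]1C(=O)C2(OC)OC | intermediate
5 | rac-alcohol from 4 (C9-OH anti to the alkene bridge; racemate, kept enantiomer drawn) | CC(=O)[C@@]1(C)C[C@H]2C(C)=C[C@@H]1[C@@H](O)C2(OC)OC | intermediate
6 | (1S)-(−)-camphanic chloride | O=C(Cl)[C@@]12CC[C@@](C)(C(=O)O1)C2(C)C | starting material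
7 | (1S)-camphanate of the kept enantiomer of 5 | CC(=O)[C@@]1(C)C[C@H]2C(C)=C[C@@H]1[C@@H](OC(=O)[C@@]34CC[C@@](C)(C(=O)O3)C4(C)C)C2(OC)OC | intermediate
8 | enantiopure alcohol | CC(=O)[C@@]1(C)C[C@H]2C(C)=C[C@@H]1[C@@H](O)C2(OC)OC | intermediate
9 | 9β-TBS ether of 8 | CC(=O)[C@@]1(C)C[C@H]2C(C)=C[C@@H]1[C@@H](O[Si](C)(C)C(C)(C)C)C2(OC)OC | intermediate
10 | potassium enolate of 9 | [K+].C=C([O-])[C@@]1(C)C[C@H]2C(C)=C[C@@H]1[C@@H](O[Si](C)(C)C(C)(C)C)C2(OC)OC | intermediate
11 | enol triflate (8,8-dimethoxy, 9β-OTBS) | C=C(OS(=O)(=O)C(F)(F)F)[C@@]1(C)C[C@H]2C(C)=C[C@@H]1[C@@H](O[Si](C)(C)C(C)(C)C)C2(OC)OC | intermediate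
12 | keto triflate (C8=O, 9β-OTBS) | C=C(OS(=O)(=O)C(F)(F)F)[C@@]1(C)C[C@H]2C(C)=C[C@@H]1[C@@H](O[Si](C)(C)C(C)(C)C)C2=O | intermediate
13 | acrolein | C=CC=O | starting material
14 | key-step precursor: endo cage with C8=O, 9β-OTBS and the 3-hydroxypenta-1,4-dien-2-yl chain on C5 (both C3 epimers) | C=CC(O)C(=C)[C@@]1(C)C[C@H]2C(C)=C[C@@H]1[C@@H](O[Si](C)(C)C(C)(C)C)C2=O | intermediate
15 | key-step product: 7-epi cis-decalin, 9β-silyloxy-3-hydroxyeremophila-1,4(15),11-trien-8-one (both C3 epimers) | C=C(C)[C@@H]1C[C@@]2(C)[C@H](C=CC(O)C2=C)[C@@H](O[Si](C)(C)C(C)(C)C)C1=O | intermediate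
16 | 7β-ketone (C7 epimer of 15) | C=C(C)[C@H]1C[C@@]2(C)[C@H](C=CC(O)C2=C)[C@@H](O[Si](C)(C)C(C)(C)C)C1=O | intermediate
17 | 7β 3,8α-diol (both C3 epimers) | C=C(C)[C@H]1C[C@@]2(C)[C@H](C=CC(O)C2=C)[C@@H](O[Si](C)(C)C(C)(C)C)[C@@H]1O | intermediate
18 | cross-conjugated dienone, 8α-OH | C=C(C)[C@H]1C[C@@]2(C)[C@H](C=CC(=O)C2=C)[C@@H](O[Si](C)(C)C(C)(C)C)[C@@H]1O | intermediate
19 | saturated 3-ketone, C4 epimers | C=C(C)[C@H]1C[C@@]2(C)[C@H](CCC(=O)C2C)[C@@H](O[Si](C)(C)C(C)(C)C)[C@@H]1O | intermediate
20 | 4β-methyl 3-ketone | C=C(C)[C@H]1C[C@@]2(C)[C@H](CCC(=O)[C@@H]2C)[C@@H](O[Si](C)(C)C(C)(C)C)[C@@H]1O | intermediate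
21 | 3α,8α-diol | C=C(C)[C@H]1C[C@@]2(C)[C@H](CC[C@@H](O)[C@@H]2C)[C@@H](O[Si](C)(C)C(C)(C)C)[C@@H]1O | intermediate
22 | tiglic acid ((E)-2-methylbut-2-enoic acid) | C/C=C(\C)C(=O)O | starting material
23 | 3α-tiglate, 8α-OH | C=C(C)[C@H]1C[C@@]2(C)[C@H](CC[C@@H](OC(=O)/C(C)=C/C)[C@@H]2C)[C@@H](O[Si](C)(C)C(C)(C)C)[C@@H]1O | intermediate
24 | 3α-tiglate 8-ketone, 9β-OTBS | C=C(C)[C@H]1C[C@@]2(C)[C@H](CC[C@@H](OC(=O)/C(C)=C/C)[C@@H]2C)[C@@H](O[Si](C)(C)C(C)(C)C)C1=O | intermediate
25 | 3α-tiglate 9β-hydroxy-8-ketone | C=C(C)[C@H]1C[C@@]2(C)[C@H](CC[C@@H](OC(=O)/C(C)=C/C)[C@@H]2C)[C@@H](O)C1=O | intermediate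
26 | senecioic acid (3-methylbut-2-enoic acid) | CC(C)=CC(=O)O | starting material
27 | CNP0375730.1 | C=C(C)[C@H]1C[C@@]2(C)[C@H](CC[C@@H](OC(=O)/C(C)=C/C)[C@@H]2C)[C@@H](OC(=O)C=C(C)C)C1=O | target

Total step count: 17. Longest linear sequence: 17 steps, from creosol.

Steps most likely to fail

1. Step 9.
   - What may go wrong: the methyl-bearing bridge may resist attack, so that the catalyst is used up by methylidene decay or by isomerising the allylic alcohol before the cage opens.
   - Fallback, from 11 back to 15: the electron-rich bridge of 11 is cleaved by ozone (CH2Cl2–MeOH, −78 °C; Me2S) beside the electron-poor vinyl triflate, giving the keto aldehyde F1. Double Wittig methylenation (Ph3P=CH2, THF, −78 to 0 °C) gives the vinyl isopropenyl cyclohexane F2. Ketal hydrolysis as in step 7 gives the ketone F3. Coupling with acrolein as in step 8 gives the tetraene alcohol F4. An ordinary ring-closing metathesis of its two monosubstituted vinyl groups (second-generation Grubbs catalyst (H2IMes)(PCy3)Cl2Ru=CHPh, CH2Cl2, 40 °C) then closes ring A to 15.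

2. Step 8.
   - What may go wrong: oxidative addition at the vinyl triflate next to quaternary C5 may be slow, so that polymerisation of acrolein or protonation of the organometal overtakes C–C bond formation.
   - Fallback, from 9 back to 14: ketone 9 is condensed with 2,4,6-triisopropylbenzenesulfonyl hydrazide to the sulfonylhydrazone F5. n-BuLi (2.2 equiv, THF, −78 to 0 °C) generates the vinyllithium (Shapiro reaction), which adds 1,2 to acrolein at −78 °C to give the ketal-protected dienol F6. Neutral transketalisation (iodine, 10 mol %, acetone, rt) unmasks C8 and gives 14.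

3. Step 13.
   - What may go wrong: facial discrimination may be poor when the ketyl-derived carbanion is protonated, or the silyl group may migrate from O9 to the O8 alkoxide in the basic medium.
   - Fallback, from 20 back to 23: LiBH(s-Bu)3 (THF, −78 °C) attacks 20 along the equatorial path opposite axial C14 and gives the axial 3β-alcohol F7. Mitsunobu esterification with tiglic acid (PPh3, DIAD, toluene) inverts C3 and leads directly to 23, the crowded 8-OH staying untouched.

Further compounds
F1 | step 9 | keto aldehyde from ozonolysis of 11 (C1 aldehyde on C10, C11 methyl ketone on C7) | CC(=O)[C@@H]1C[C@](C)(C(=C)OS(=O)(=O)C(F)(F)F)[C@H](C=O)[C@@H](O[Si](C)(C)C(C)(C)C)C1(OC)OC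
F2 | step 9 | vinyl isopropenyl cyclohexane ketal | C=C(C)[C@@H]1C[C@](C)(C(=C)OS(=O)(=O)C(F)(F)F)[C@H](C=C)[C@@H](O[Si](C)(C)C(C)(C)C)C1(OC)OC
F3 | step 9 | vinyl isopropenyl cyclohexanone | C=C(C)[C@@H]1C[C@](C)(C(=C)OS(=O)(=O)C(F)(F)F)[C@H](C=C)[C@@H](O[Si](C)(C)C(C)(C)C)C1=O
F4 | step 9 | tetraene alcohol (both C3 epimers) | C=C(C)[C@@H]1C[C@](C)(C(=C)C(O)C=C)[C@H](C=C)[C@@H](O[Si](C)(C)C(C)(C)C)C1=O
F5 | step 8 | 2,4,6-triisopropylbenzenesulfonylhydrazone of 9 | CC(=NNS(=O)(=O)c1c(C(C)C)cc(C(C)C)cc1C(C)C)[C@@]1(C)C[C@H]2C(C)=C[C@@H]1[C@@H](O[Si](C)(C)C(C)(C)C)C2(OC)OC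
F6 | step 8 | 8,8-dimethoxy analogue of 14 (both C3 epimers) | C=CC(O)C(=C)[C@@]1(C)C[C@H]2C(C)=C[C@@H]1[C@@H](O[Si](C)(C)C(C)(C)C)C2(OC)OC
F7 | step 13 | 3β,8α-diol (axial 3β-OH) | C=C(C)[C@H]1C[C@@]2(C)[C@H](CC[C@H](O)[C@@H]2C)[C@@H](O[Si](C)(C)C(C)(C)C)[C@@H]1O
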